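**Plan**
- **Cuts.** First the two ester C–O bonds (O8 tiglate, O9 senecioate) are cut, and a C3=C4 double bond is written into ring A. Then C3–C4 is cut and C1–C4 joined instead. This shrinks ring A (C1–C2–C3–C4–C5–C10) to the cyclobutane C1–C4–C5–C10, with C2/C3 as an acetyl arm on C1 and C4 tied to O9. Finally C1–C10 and C4–C5 are cut ([2+2]) to give a monocyclic ring B vinylogous ester.
- **Enabling feature.** In ring A the C2 ketone is β to the methyl-bearing C4, so C2–C3–C4 is an aldol retron. O9 on ring B lies on the α face, syn to both ring A bonds at the fusion (C10–C1 and C5–C4). O9 can therefore carry C4, C1, C2 and C3 as a 4-oxopent-2-en-2-yl ether.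
- **Forward order.** Ring B is made first by an organocatalytic annulation. A crossed [2+2] then gives the O9-bridged cyclobutane. A two-carbon ring expansion builds ring A and frees O9. The two esters come last.
- **Stereochemistry.** C7 is set by catalysis. C8 is set anti to C7, and C9 by equatorial hydride delivery. C5 and C10 are set together in one event through the O9 tether. C4 is set by α-face protonation.

Key step: step 10

Remark: eremophilane numbering is used (ring A = C1–C5, C10; ring B = C5–C10; β = face of the C5 methyl; MEM = (2-methoxyethoxy)methyl). The (S)-diarylprolinol silyl ether is assumed to shield the enal as in its established β-functionalisations; if the sense is opposite, its antipode is used.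

**Step 1**
Reactants: 1 methacrolein; 2 (triphenylphosphoranylidene)acetaldehyde
Product: 3 (2E)-4-methylpenta-2,4-dienal
Conditions: toluene, 80 °C
Reagents that add atoms: none
Why: Wittig olefination with a stabilised formyl ylide gives the E-enal and keeps the 1,1-disubstituted alkene that becomes the isopropenyl group.

**Step 2**
Reactants: 3 (2E)-4-methylpenta-2,4-dienal; 4 tert-butyl 3-oxobutanoate
Product: 7 (5R)-5-(prop-1-en-2-yl)cyclohex-2-en-1-one, via Michael adduct 5 (not isolated), via cyclohexenone tert-butyl ester 6 (not isolated)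
Conditions: (S)-2-{bis[3,5-bis(trifluoromethyl)phenyl](trimethylsilyloxy)methyl}pyrrolidine (10 mol %), PhCO2H (10 mol %), neat, rt; then TsOH·H2O (20 mol %), toluene, 80 °C
Reagents that add atoms: none
Why: Iminium-catalysed Michael addition of the β-keto ester to the β-carbon of the enal (1,4-addition is the normal mode, and the shielded face of the iminium ion sets C7) is followed by acid-induced intramolecular aldol condensation, loss of 2-methylpropene and decarboxylation, which together make an organocatalytic Robinson-type annulation.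

**Step 3**
Reactants: 7 (5R)-5-(prop-1-en-2-yl)cyclohex-2-en-1-one
Product: 8 (5R)-1-methyl-5-(prop-1-en-2-yl)cyclohex-2-en-1-ol (both carbinol epimers)
Conditions: MeLi, Et2O, −78 °C
Reagents that add atoms: methyllithium, [Li]C
Why: 1,2-Addition of a hard organolithium to the enone brings in the future C5 methyl, and the carbinol configuration is irrelevant because that centre becomes sp2 in step 4.

**Step 4**
Reactants: 8 (5R)-1-methyl-5-(prop-1-en-2-yl)cyclohex-2-en-1-ol
Product: 9 (5S)-3-methyl-5-(prop-1-en-2-yl)cyclohex-2-en-1-one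
Conditions: pyridinium chlorochromate C5H5NH[CrO3Cl], 4 Å MS, CH2Cl2, rt
Reagents that add atoms: pyridinium chlorochromate, [O-][Cr](=O)(=O)Cl.c1cc[nH+]cc1
Why: In this oxidative 1,3-transposition of a tertiary allylic alcohol (Babler–Dauben oxidation) the chromate ester shifts [3,3] to C9 and is oxidised there, so the carbonyl oxygen comes from the reagent and C7 is untouched.

**Step 5**
Reactants: 9 (5S)-3-methyl-5-(prop-1-en-2-yl)cyclohex-2-en-1-one
Product: 10 (5R,6R)-6-hydroxy-3-methyl-5-(prop-1-en-2-yl)cyclohex-2-en-1-one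
Conditions: LiN(i-Pr)2, THF, −78 °C; then 2-(phenylsulfonyl)-3-phenyloxaziridine, −78 °C
Reagents that add atoms: 2-(phenylsulfonyl)-3-phenyloxaziridine, O=S(=O)(c1ccccc1)N1OC1c1ccccc1
Why: Kinetic α′-deprotonation gives the cross-conjugated enolate, and in the oxaziridine enolate hydroxylation the oxidant approaches C8 anti to the neighbouring isopropenyl group, which gives the trans 8α-alcohol.

**Step 6**
Reactants: 10 (5R,6R)-6-hydroxy-3-methyl-5-(prop-1-en-2-yl)cyclohex-2-en-1-one
Product: 11 (5R,6R)-6-[(2-methoxyethoxy)methoxy]-3-methyl-5-(prop-1-en-2-yl)cyclohex-2-en-1-one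
Conditions: MEMCl, i-Pr2NEt, CH2Cl2, 0 °C to rt
Reagents that add atoms: 2-methoxyethoxymethyl chloride, COCCOCCl
Why: Acetal-type O-alkylation under weakly basic conditions does not enolise the α-oxy ketone, and unlike a silyl group the MEM group cannot migrate to O9 in the basic steps 8 and 11.

**Step 7**
Reactants: 11 (5R,6R)-6-[(2-methoxyethoxy)methoxy]-3-methyl-5-(prop-1-en-2-yl)cyclohex-2-en-1-one
Product: 12 (1S,5R,6R)-6-[(2-methoxyethoxy)methoxy]-3-methyl-5-(prop-1-en-2-yl)cyclohex-2-en-1-ol
Conditions: Li[HB(s-Bu)3], THF, −78 °C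
Reagents that add atoms: none
Why: In this 1,2-reduction by a bulky trialkylborohydride the β,β-disubstituted C5 blocks 1,4-delivery, and equatorial (β-face) attack on the half-chair with equatorial C7 and C8 groups gives the pseudoaxial 9α-alcohol, cis to O8.

**Step 8**
Reactants: 12 (1S,5R,6R)-6-[(2-methoxyethoxy)methoxy]-3-methyl-5-(prop-1-en-2-yl)cyclohex-2-en-1-ol; 13 pent-3-yn-2-one
Product: 14 (3E)-4-{[(1S,5R,6R)-6-[(2-methoxyethoxy)methoxy]-3-methyl-5-(prop-1-en-2-yl)cyclohex-2-en-1-yl]oxy}pent-3-en-2-one
Conditions: NaH (0.2 equiv), THF, 0 °C to rt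
Reagents that add atoms: none
Why: Base-catalysed oxa-Michael addition of the alkoxide to the ynone and protonation of the allenolate give the more stable E vinylogous ester, which hangs C4 (with its methyl), C1, C2 and C3 on O9 without touching a stereocentre.

**Step 9**
Reactants: 14 (3E)-4-{[(1S,5R,6R)-6-[(2-methoxyethoxy)methoxy]-3-methyl-5-(prop-1-en-2-yl)cyclohex-2-en-1-yl]oxy}pent-3-en-2-one
Product: 15 O9-bridged cyclobutane (2-oxabicyclo[2.1.1]hexane fused to ring B; new bonds C1–C10 and C4–C5 on the α face; O9–C4 ether; 1-acetyl; 4-methyl; 5β-methyl; 10β-H; 7β-isopropenyl; 8α-OMEM)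
Conditions: hν (300 nm), degassed MeCN (5 mM), rt
Reagents that add atoms: none
Why: In this crossed intramolecular enone–alkene [2+2] photocycloaddition of a 3-oxa-1,5-diene, either first bond (C1–C10 or C4–C5) closes a five-membered ring through O9 (rule of five), so only the crossed adduct can form, and the two-atom C9–O9 tether on the α face forces both new bonds onto that face, which sets quaternary C5 and C10 together.

**Step 10**
Reactants: 15 O9-bridged cyclobutane
Product: 17 9α-hydroxy-8α-[(2-methoxyethoxy)methoxy]-10βH-eremophila-3,11-dien-2-one, via seco-diketone 16 (not isolated)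
Conditions: pyrrolidine (1.2 equiv), AcOH (1.2 equiv), MeCN–H2O (10:1), 50 °C
Reagents that add atoms: none
Why: Proposed new method: pyrrolidinium acetate converts the acetyl C2=O of 15 into an iminium ion, and the push of the O9 lone pair on C4, this pull on C1 and the strain of the 2-oxabicyclo[2.1.1]hexane cleave the C1–C4 bond in a retro-aldol (retro-Mannich-like) fragmentation, after which water turns the oxocarbenium/enamine pair into seco-diketone 16. The enamine of the same methyl ketone then re-forms at C3 and closes on the C4 carbonyl in a 6-(enolendo)-exo-trig aldol closure of ring A, and loss of water gives the C3=C4 enone, so the four-membered ring C1–C4–C5–C10 has taken up C2 and C3 and O9 is released as the free 9α-alcohol. The closest known reaction types are the de Mayo sequence (retro-aldol opening of a 2-acylcyclobutanol followed by aldol cyclodehydration of the 1,5-diketone) and the retro-Mannich/Mannich reorganisation of vinylogous amide photoadducts; what is new is the O-alkyl donor and the single amine-mediated operation. No stereocentre is created: C5 (quaternary) and C10 (β to C2) are not enolisable and pass unchanged into the cis-decalin, while C1 and C4 lose their configuration by design. The step needs regioselective reclosure (C3 onto C4, not the C4 methyl onto C2), which is secured because only the unhindered C2 ketone condenses with the secondary amine, whereas the C4 ketone, neopentyl next to C5 and partly masked as its O9 hemiketal, can act only as the electrophile, and closure from C1 would merely return the cyclobutane.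

**Step 11**
Reactants: 17 9α-hydroxy-8α-[(2-methoxyethoxy)methoxy]-10βH-eremophila-3,11-dien-2-one
Product: 18 9α-hydroxy-8α-[(2-methoxyethoxy)methoxy]-10βH-eremophil-11-en-2-one (4β-methyl)
Conditions: Li, NH3(l)–THF, t-BuOH (1 equiv), −78 °C; then solid NH4Cl
Reagents that add atoms: none
Why: In this dissolving-metal conjugate reduction the enone radical anion is protonated at C4 on the α face, axially in the conformer that keeps the C7 and C8 groups equatorial and with the syn-axial 9α-OH as the nearest proton source, so the C4 methyl ends equatorial and cis to the C5 methyl, while the isolated alkene and the MEM acetal are inert and the ketone is stored as its enolate until the quench.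

**Step 12**
Reactants: 18 9α-hydroxy-8α-[(2-methoxyethoxy)methoxy]-10βH-eremophil-11-en-2-one; 19 3-methylbut-2-enoyl chloride
Product: 20 8α-[(2-methoxyethoxy)methoxy]-9α-(3-methylbut-2-enoyloxy)-10βH-eremophil-11-en-2-one
Conditions: pyridine, DMAP (cat.), CH2Cl2, 0 to 40 °C
Reagents that add atoms: none
Why: DMAP-catalysed acylation of the only free hydroxyl can be forced at the hindered axial O9 because no neighbouring free OH allows acyl migration, and the weak base avoids deconjugation of the senecioyl unit.

**Step 13**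
Reactants: 20 8α-[(2-methoxyethoxy)methoxy]-9α-(3-methylbut-2-enoyloxy)-10βH-eremophil-11-en-2-one
Product: 21 8α-hydroxy-9α-(3-methylbut-2-enoyloxy)-10βH-eremophil-11-en-2-one
Conditions: ZnBr2, CH2Cl2, 0 °C to rt; aqueous work-up
Reagents that add atoms: none
Why: Chelation-assisted Lewis acid cleavage of the MEM ether is non-basic, so the senecioate should stay on O9, and it is mild enough to spare the isopropenyl group, the ketone and the enoate.

**Step 14**
Reactants: 21 8α-hydroxy-9α-(3-methylbut-2-enoyloxy)-10βH-eremophil-11-en-2-one; 22 (2E)-2-methylbut-2-enoyl chloride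
Product: 23 8α-[(2E)-2-methylbut-2-enoyloxy]-9α-(3-methylbut-2-enoyloxy)-10βH-eremophil-11-en-2-one (target)
Conditions: pyridine, DMAP (cat.), CH2Cl2, 0 °C
Reagents that add atoms: none
Why: DMAP-catalysed acylation of the unhindered equatorial 8α-alcohol should outrun acyl migration, and the E geometry of the tigloyl unit is retained.

**Compound list**
1 | methacrolein | C=C(C)C=O | starting material
2 | (triphenylphosphoranylidene)acetaldehyde | O=CC=P(c1ccccc1)(c1ccccc1)c1ccccc1 | starting material
3 | (2E)-4-methylpenta-2,4-dienal | C=C(C)/C=C/C=O | intermediate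
4 | tert-butyl 3-oxobutanoate | CC(=O)CC(=O)OC(C)(C)C | starting material
5 | tert-butyl (3R)-2-acetyl-4-methyl-3-(2-oxoethyl)pent-4-enoate (C2 epimers) | C=C(C)[C@H](CC=O)C(C(C)=O)C(=O)OC(C)(C)C | intermediate
6 | tert-butyl (6R)-2-oxo-6-(prop-1-en-2-yl)cyclohex-3-ene-1-carboxylate (C1 epimers) | C=C(C)[C@H]1C(C(=O)OC(C)(C)C)C(=O)C=CC1 | intermediate
7 | (5R)-5-(prop-1-en-2-yl)cyclohex-2-en-1-one | C=C(C)[C@H]1CC(=O)C=CC1 | intermediate
8 | (5R)-1-methyl-5-(prop-1-en-2-yl)cyclohex-2-en-1-ol (carbinol epimers) | C=C(C)[C@H]1CC(C)(O)C=CC1 | intermediate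
9 | (5S)-3-methyl-5-(prop-1-en-2-yl)cyclohex-2-en-1-one | C=C(C)[C@H]1CC(C)=CC(=O)C1 | intermediate
10 | (5R,6R)-6-hydroxy-3-methyl-5-(prop-1-en-2-yl)cyclohex-2-en-1-one | C=C(C)[C@H]1CC(C)=CC(=O)[C@@H]1O | intermediate
11 | (5R,6R)-6-[(2-methoxyethoxy)methoxy]-3-methyl-5-(prop-1-en-2-yl)cyclohex-2-en-1-one | C=C(C)[C@H]1CC(C)=CC(=O)[C@@H]1OCOCCOC | intermediate
12 | (1S,5R,6R)-6-[(2-methoxyethoxy)methoxy]-3-methyl-5-(prop-1-en-2-yl)cyclohex-2-en-1-ol | C=C(C)[C@H]1CC(C)=C[C@H](O)[C@@H]1OCOCCOC | intermediate
13 | pent-3-yn-2-one | CC#CC(C)=O | starting material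
14 | (3E)-4-{[(1S,5R,6R)-6-[(2-methoxyethoxy)methoxy]-3-methyl-5-(prop-1-en-2-yl)cyclohex-2-en-1-yl]oxy}pent-3-en-2-one | C=C(C)[C@H]1CC(C)=C[C@H](O/C(C)=C/C(C)=O)[C@@H]1OCOCCOC | intermediate
15 | O9-bridged cyclobutane C1–C4–C5–C10 (2-oxabicyclo[2.1.1]hexane fused to ring B; acetyl on C1 turned away from the C5 methyl; the C1 configuration has no consequence) | C=C(C)[C@H]1C[C@@]2(C)[C@@H]3[C@@H](C(C)=O)[C@@]2(C)O[C@@H]3[C@@H]1OCOCCOC | intermediate
16 | seco-diketone (ring B cyclohexanol with 5α-acetyl, 5β-methyl, 10α-(2-oxopropyl), 9α-OH, 8α-OMEM, 7β-isopropenyl) | C=C(C)[C@H]1C[C@@](C(C)=O)(C)[C@H](CC(C)=O)[C@H](O)[C@@H]1OCOCCOC | intermediate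
17 | 9α-hydroxy-8α-[(2-methoxyethoxy)methoxy]-10βH-eremophila-3,11-dien-2-one | C=C(C)[C@H]1C[C@@]2(C)[C@H](CC(=O)C=C2C)[C@H](O)[C@@H]1OCOCCOC | intermediate
18 | 9α-hydroxy-8α-[(2-methoxyethoxy)methoxy]-10βH-eremophil-11-en-2-one | C=C(C)[C@H]1C[C@@]2(C)[C@H](CC(=O)C[C@@H]2C)[C@H](O)[C@@H]1OCOCCOC | intermediate
19 | 3-methylbut-2-enoyl chloride | CC(C)=CC(=O)Cl | starting material
20 | 8α-[(2-methoxyethoxy)methoxy]-9α-(3-methylbut-2-enoyloxy)-10βH-eremophil-11-en-2-one | C=C(C)[C@H]1C[C@@]2(C)[C@H](CC(=O)C[C@@H]2C)[C@H](OC(=O)C=C(C)C)[C@@H]1OCOCCOC | intermediate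
21 | 8α-hydroxy-9α-(3-methylbut-2-enoyloxy)-10βH-eremophil-11-en-2-one | C=C(C)[C@H]1C[C@@]2(C)[C@H](CC(=O)C[C@@H]2C)[C@H](OC(=O)C=C(C)C)[C@@H]1O | intermediate
22 | (2E)-2-methylbut-2-enoyl chloride | C/C=C(\C)C(=O)Cl | starting material
23 | 8α-[(2E)-2-methylbut-2-enoyloxy]-9α-(3-methylbut-2-enoyloxy)-10βH-eremophil-11-en-2-one | C=C(C)[C@H]1C[C@@]2(C)[C@H](CC(=O)C[C@@H]2C)[C@H](OC(=O)C=C(C)C)[C@@H]1OC(=O)/C(C)=C/C | target

Total steps: 14. Longest linear sequence: 14.

**Steps most likely to fail**

**Step 10.** The reclosure may lose its regiocontrol, with the methyl of the C4 acetyl attacking C2. The sequence may also stall at the hemiketal or at the O9-to-C4 oxa-Michael stage.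
- The fallback sets out from 15. The kinetic lithium enolate of the acetyl group (LiN(i-Pr)2, −78 °C) is C-phosphorylated with ClP(OEt)2 and air-oxidised to the cage β-keto phosphonate F1.
- Dilute aqueous HCl in THF then brings about the classical acid retro-aldol opening of C1–C4 to the seco hydroxy keto phosphonate F2.
- LiCl/DBU closes C3=C4 by an intramolecular Horner–Wadsworth–Emmons reaction, in which only C3 can be the nucleophile. The fallback comes back to the route at 17.

**Step 9.** The acyclic chromophore may waste its excitation in E/Z isomerisation. The 1,4-biradical may also revert faster than it closes a bond between two fully substituted carbons.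
- The fallback sets out from 12 and replaces light by a thermal ketene cycloaddition. O-alkylation with 2-bromopropanoic acid (NaH) gives the 2-alkoxypropanoic acid F3.
- (COCl)2 and then Et3N in refluxing toluene generate the alkoxy(methyl)ketene. Its intramolecular [2+2] cycloaddition joins the carbonyl carbon to C10 and the α-carbon to the more substituted C5. This gives the same oxa-bridged cage as its C1 cyclobutanone F4.
- A Wittig reaction with Ph3P=C(CH3)OCH3 gives the enol ether F5, and mild acid hydrolysis comes back to the route at 15.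

**Step 7.** Facial selectivity of hydride delivery may be poor, or 1,4-reduction may compete.
- The fallback sets out from 11. A Luche reduction (NaBH4, CeCl3·7H2O, MeOH) follows the intrinsic axial bias and gives the 9β-alcohol F6.
- A Mitsunobu inversion (4-nitrobenzoic acid, PPh3, DIAD) gives the 9α-(4-nitrobenzoate) F7.
- K2CO3 in MeOH removes the ester and comes back to the route at 12.

**Further compounds**
F1 | step 10 | cage β-keto phosphonate (15 with C3 bearing P(O)(OEt)2) | C=C(C)[C@H]1C[C@@]2(C)[C@@H]3[C@@H](C(=O)CP(=O)(OCC)OCC)[C@@]2(C)O[C@@H]3[C@@H]1OCOCCOC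
F2 | step 10 | seco hydroxy keto phosphonate (16 with C3 bearing P(O)(OEt)2) | C=C(C)[C@H]1C[C@@](C(C)=O)(C)[C@H](CC(=O)CP(=O)(OCC)OCC)[C@H](O)[C@@H]1OCOCCOC
F3 | step 9 | 2-alkoxypropanoic acid from 12 (side-chain epimers) | C=C(C)[C@H]1CC(C)=C[C@H](OC(C)C(=O)O)[C@@H]1OCOCCOC
F4 | step 9 | oxa-bridged cage C1 cyclobutanone | C=C(C)[C@H]1C[C@@]2(C)[C@@H]3C(=O)[C@@]2(C)O[C@@H]3[C@@H]1OCOCCOC
F5 | step 9 | cage 1-(1-methoxyethylidene) enol ether | C=C(C)[C@H]1C[C@@]2(C)[C@@H]3C(=C(C)OC)[C@@]2(C)O[C@@H]3[C@@H]1OCOCCOC
F6 | step 7 | 9β-alcohol, C1 epimer of 12 | C=C(C)[C@H]1CC(C)=C[C@@H](O)[C@@H]1OCOCCOC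
F7 | step 7 | 9α-(4-nitrobenzoate) of 12 | C=C(C)[C@H]1CC(C)=C[C@H](OC(=O)c2ccc(cc2)[N+](=O)[O-])[C@@H]1OCOCCOC
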